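To whoever takes over the bench: the flasks east, south and north below are yours, and the winter and summer runs are what I have to judge them by.

| flask | starting material | partner | temperature | remark | time |
|---|---|---|---|---|---|
| winter | 0.95 M | 1.3 equiv | 99 °C | run made earlier |  |
| summer | 1.4 M | 1.3 equiv | 107 °C | run made earlier |  |
| east | 1.9 M | 1.30 equiv | 95 °C |  | 12 min |
| south | 1.9 M | 1.30 equiv |  | at 110 °C until 8.0 min, from then on at 95 °C | 12 min |
| north | 1.9 M | 1.30 equiv | 110 °C |  | 12 min |

- winter (time / min: target / %): 1.00: 2.0; 2.00: 5.8; 4.00: 7.9; 8.00: 12.8; 15.0: 17.5
- summer (time / min: target / %): 1.50: 8.8; 3.00: 13.9; 4.00: 15.5; 6.00: 19.3; 8.00: 21.3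

(standard deviation of a reading: 0.5 percentage points)

* the flask with the highest amount of target, in percent of the starting material charged ("all alike" if they lie within 1.5 percentage points) (east / south / north / all alike)
* final target, as a percentage of the starting material charged, in east
* final target, as a percentage of the starting material charged, in south
* final target, as a percentage of the starting material charged, in north



In the summer run, target climbs from 15.5 % at 4.00 min to 21.3 % at 8.00 min, a factor of 1.37. I call this factor, target at a given time over target at half that time, the doubling gain. A flask making target at a steady pace reads two, and a flask at a standstill reads one, which is the zero of my scale. The winter run, cooler and more dilute, reads 1.62 over the same times, which is higher, though both are readings with their scatter.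

When you come, each flask will hold target beside unused starting material and partner. North is hotter and stronger than the summer run, so I expect its gain from half time to the end to lie below the summer figure, and the gain of the cooler east to lie above north's. The flasks should therefore draw together. Please keep to 12 min: the winter run stops at 15.0 min and the summer run at 8.00 min, and a gain read over one doubling doesn't tell what the next doubling brings.

The forecast, made from these same runs, gives 24.5 % for east, 29 % for south and 27.5 % for north. It names south as highest, where target “creeps upward on cooling”, so it keeps the flasks further apart than I expect.

East ends at 25.3 %, south at 25.5 % and north at 25.3 %, so the answer is all alike.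

    starting material + partner → target, rate k1*[starting material]^1.5*[partner] (k = 7.60 × 10⁻⁴ /M^1.5/s, Ea = 66.0 kJ/mol)
    starting material + target → side product (k = 4.40 × 10⁻⁴ /M/s, Ea = 66.0 kJ/mol)
    2 partner → homo dimer (k = 0.00170 /M/s, Ea = 85.0 kJ/mol)
    (constants at 110 °C)

At 12.0 min, south makes target 1.07 times as fast as it uses it up, each step taken net, which is close to the maximum of an intermediate. North's doubling gain from 6.00 min to 12.0 min is 1.04, below the summer figure. East's over the same times is 1.29, above north's.

(The data were computed with made-up constants; the scatter is artificial.)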